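**Strategy.** Everything rests on reading ring A, the cyclohexene of the non-hydroxylated phthalide (C3a, C4, C5, C6, C7, C7a), as a Diels–Alder adduct: its tetrasubstituted C3a=C7a alkene flanked by four sp3 carbons is the retron. The key step is a catalytic enantioselective [4+2] of a push–pull 2-silyloxy diene (C4=C3a–C7a=C7, ester on C7a, masked aldehyde on C7) with acrolein (C5=C6); it forms C4–C5 and C6–C7 and sets C6 and C7. The adduct is annulated to a cis-fused cyclohexenone, whose silyl dienol ether adds an acyl ynoate anti to ring A to give the bicyclo[2.2.2]octene; carbinol inversion and two lactonisations finish.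

Key step: step 3

Assumption: the (S)-oxazaborolidinium salt is taken to give the (5S,6S) adduct 6; if the sense of induction is the opposite, its enantiomer is used. Intermediates are numbered as cyclohexenes, naphthalenes or 1,4-ethanonaphthalenes; "ring A" is always the cyclohexene that becomes C3a–C7a of the non-hydroxylated phthalide.

Step 1
Reactants: 1 methyl acetoacetate; 2 2,2-dimethoxyacetaldehyde
Product: 3 methyl (2Z)-2-acetyl-4,4-dimethoxybut-2-enoate
Conditions: piperidine (10 mol %), AcOH (10 mol %), CH2Cl2, 4 Å MS, 0 °C to rt; E isomer re-equilibrated under the same conditions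
Reagents that add atoms: none
Why: Knoevenagel condensation; reversible amine addition equilibrates the alkene, and the Z isomer (acetal cis to the ester) is collected because it places the acetal on the outside of the diene in step 3.

Step 2
Reactants: 3 methyl (2Z)-2-acetyl-4,4-dimethoxybut-2-enoate
Product: 4 methyl (2Z)-2-{1-[(tert-butyldimethylsilyl)oxy]ethenyl}-4,4-dimethoxybut-2-enoate
Conditions: TBSOTf, Et3N, CH2Cl2, −78 to 0 °C
Reagents that add atoms: tert-butyldimethylsilyl triflate, CC(C)(C)[Si](C)(C)OS(=O)(=O)C(F)(F)F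
Why: Soft enolisation of the methyl ketone gives the cross-conjugated 2-silyloxy diene, the usual way to turn an alkylidene β-keto ester into a Diels–Alder diene.

Step 3
Reactants: 4 methyl (2Z)-2-{1-[(tert-butyldimethylsilyl)oxy]ethenyl}-4,4-dimethoxybut-2-enoate; 5 acrolein
Product: 6 methyl (5S,6S)-2-[(tert-butyldimethylsilyl)oxy]-6-(dimethoxymethyl)-5-formylcyclohex-1-ene-1-carboxylate
Conditions: (S)-3,3-diphenyl-1-(2-methylphenyl)tetrahydro-1H,3H-pyrrolo[1,2-c][1,3,2]oxazaborole (20 mol %), HNTf2 (16 mol %), CH2Cl2, −78 °C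
Reagents that add atoms: none
Why: Normal-electron-demand, concerted but asynchronous [4+2] cycloaddition in which the silyl-enol-ether terminus (future C4) leads the bonding to the β-carbon of boron-bound acrolein (C5) and the ester-bearing terminus (C7) closes on the α-carbon (C6). The closest known reaction type is the oxazaborolidinium-catalysed enantioselective Diels–Alder reaction of 2-silyloxy-1,3-dienes with α,β-unsaturated aldehydes and esters. Ring A is closed by intermolecular [4+2] annulation, no ring existing beforehand. C6 and C7 should come out cis because the acetal sits on the outside of the Z-configured diene terminus and the formyl group takes the endo position; their absolute sense is set by the catalyst, whose aryl group shields one face of the coordinated s-trans enal. The step needs regioselectivity, secured by the push–pull polarisation (the silyloxy group on C3a makes C4 the nucleophilic terminus, the ester on C7a makes C7 the electrophilic one, which agrees with the "para" and "ortho" rules), and chemoselective activation of the aldehyde over the diene ester, secured by the higher Lewis basicity of acrolein and the low temperature.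

Step 4
Reactants: 7 triphenylphosphine hydrobromide; 8 ethyl vinyl ether
Product: 9 (1-ethoxyethyl)triphenylphosphonium bromide
Conditions: CH2Cl2, 0 °C to rt
Reagents that add atoms: none
Why: Protonation of the enol ether at carbon gives an oxocarbenium ion that triphenylphosphine captures, the reaction type by which 2-tetrahydropyranylphosphonium salts are made from dihydropyran.

Step 5
Reactants: 6 methyl (5S,6S)-2-[(tert-butyldimethylsilyl)oxy]-6-(dimethoxymethyl)-5-formylcyclohex-1-ene-1-carboxylate; 9 (1-ethoxyethyl)triphenylphosphonium bromide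
Product: 10 methyl 2-[(tert-butyldimethylsilyl)oxy]-6-(dimethoxymethyl)-5-(2-ethoxyprop-1-en-1-yl)cyclohex-1-ene-1-carboxylate (5,6-cis as in 6; enol ether E/Z mixture)
Conditions: 9, KN(SiMe3)2, THF, −78 °C; then 6, −78 to −20 °C
Reagents that add atoms: none
Why: Wittig olefination with an α-alkoxyalkylidene ylide (a masked acetonyl group); the reactive ylide should add to the aldehyde at −78 °C faster than it deprotonates the adjacent stereocentre, and the enol ether geometry is irrelevant because it is hydrolysed in step 8.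

Step 6
Reactants: 10 methyl 2-[(tert-butyldimethylsilyl)oxy]-6-(dimethoxymethyl)-5-(2-ethoxyprop-1-en-1-yl)cyclohex-1-ene-1-carboxylate
Product: 11 methyl 6-(dimethoxymethyl)-5-(2-ethoxyprop-1-en-1-yl)-2-{[(trifluoromethyl)sulfonyl]oxy}cyclohex-1-ene-1-carboxylate (5,6-cis)
Conditions: CsF, PhNTf2, DME, rt
Reagents that add atoms: N-phenylbis(trifluoromethanesulfonimide), O=S(=O)(N(c1ccccc1)S(=O)(=O)C(F)(F)F)C(F)(F)F
Why: Fluoride cleaves the O–Si bond to the stabilised β-keto ester enolate, which is O-triflated by the N-aryl triflimide; the ethyl enol ether and the acetal are inert to these conditions.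

Step 7
Reactants: 11 methyl 6-(dimethoxymethyl)-5-(2-ethoxyprop-1-en-1-yl)-2-{[(trifluoromethyl)sulfonyl]oxy}cyclohex-1-ene-1-carboxylate; 12 pent-1-yne
Product: 13 methyl 6-(dimethoxymethyl)-5-(2-ethoxyprop-1-en-1-yl)-2-(pent-1-yn-1-yl)cyclohex-1-ene-1-carboxylate (5,6-cis)
Conditions: PdCl2(PPh3)2 (5 mol %), CuI (10 mol %), Et3N, THF, rt
Reagents that add atoms: none
Why: Sonogashira coupling of a β-triflyloxy enoate with a terminal alkyne installs the five carbons of the future butylidene group of ring A, the cis enyne–ester geometry being fixed by the ring.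

Step 8
Reactants: 13 methyl 6-(dimethoxymethyl)-5-(2-ethoxyprop-1-en-1-yl)-2-(pent-1-yn-1-yl)cyclohex-1-ene-1-carboxylate
Product: 15 methyl (4aR,8aR)-6-oxo-2-(pent-1-yn-1-yl)-3,4,4a,5,6,8a-hexahydronaphthalene-1-carboxylate, via keto aldehyde 14 (not isolated)
Conditions: 1 M HCl, THF, 0 °C to rt; then TsOH·H2O (20 mol %), toluene, 4 Å MS, 50 °C
Reagents that add atoms: water, O
Why: Aqueous acid hydrolyses the enol ether to the methyl ketone and the acetal to the aldehyde, and acid-catalysed intramolecular aldol condensation (6-enolendo-exo-trig, then dehydration) closes the cyclohexenone; the cis ring fusion is inherited from 6 because no bond to either ring-fusion carbon is broken.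

Step 9
Reactants: 16 methyl propiolate; 17 pentanoic anhydride
Product: 18 methyl 4-oxooct-2-ynoate
Conditions: LiN(SiMe3)2, THF, −78 °C; then added to 17 (2 equiv), THF, −78 °C
Reagents that add atoms: none
Why: Inverse-addition acylation of the lithium acetylide with an anhydride at −78 °C should stop at the ynone because the electron-poor acetylide adds only slowly to the conjugated ketone formed.

Step 10
Reactants: 15 methyl (4aR,8aR)-6-oxo-2-(pent-1-yn-1-yl)-3,4,4a,5,6,8a-hexahydronaphthalene-1-carboxylate
Product: 19 methyl 6-[(tert-butyldimethylsilyl)oxy]-2-(pent-1-yn-1-yl)-3,4,4a,8a-tetrahydronaphthalene-1-carboxylate (4a,8a-cis as in 15)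
Conditions: LiN(iPr)2, THF, −78 °C; then TBSOTf, −78 °C
Reagents that add atoms: tert-butyldimethylsilyl triflate, CC(C)(C)[Si](C)(C)OS(=O)(=O)C(F)(F)F
Why: Kinetic deprotonation of the enone at the α′-methylene and O-silylation give the cross-conjugated 2-silyloxy-1,3-diene; the low temperature avoids equilibration to the extended dienolate through the doubly allylic C8a hydrogen, which would erase that stereocentre.

Step 11
Reactants: 19 methyl 6-[(tert-butyldimethylsilyl)oxy]-2-(pent-1-yn-1-yl)-3,4,4a,8a-tetrahydronaphthalene-1-carboxylate; 18 methyl 4-oxooct-2-ynoate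
Product: 21 dimethyl 9-oxo-3-pentanoyl-6-(pent-1-yn-1-yl)-1,4,4a,7,8,8a-hexahydro-1,4-ethanonaphthalene-2,5-dicarboxylate (ring A syn to the C9–C10 bridge), via silyl enol ether cycloadduct 20 (not isolated)
Conditions: toluene, 40 °C; then 1 M HCl, THF, 0 °C
Reagents that add atoms: none
Why: Diels–Alder reaction of a 2-silyloxycyclohexa-1,3-diene with an acyl ynoate: the silyloxy-activated terminus bonds to the alkyne carbon β to the ketone (the stronger acceptor), so the ester ends up next to the future carbinol bridge; the dienophile approaches the diene face opposite to the cis-fused ring A, which sets both bridgeheads and places ring A syn to the oxygenated bridge; hydrolysis of the silyl enol ether at 0 °C gives the ketone before an Alder–Rickert cycloreversion can set in.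

Step 12
Reactants: 21 dimethyl 9-oxo-3-pentanoyl-6-(pent-1-yn-1-yl)-1,4,4a,7,8,8a-hexahydro-1,4-ethanonaphthalene-2,5-dicarboxylate
Product: 22 dimethyl 9-hydroxy-3-pentanoyl-6-(pent-1-yn-1-yl)-1,4,4a,7,8,8a-hexahydro-1,4-ethanonaphthalene-2,5-dicarboxylate (9-OH on the face turned to ring A)
Conditions: NaBH4, MeOH/CH2Cl2, −78 °C
Reagents that add atoms: none
Why: Borohydride should reduce the strained saturated ketone in preference to the hindered conjugated ketone and attack from the open face above the tetrasubstituted alkene bridge, the other face being screened by the C8 methylene of ring A, so the carbinol forms with the configuration opposite to that of the target.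

Step 13
Reactants: 22 dimethyl 9-hydroxy-3-pentanoyl-6-(pent-1-yn-1-yl)-1,4,4a,7,8,8a-hexahydro-1,4-ethanonaphthalene-2,5-dicarboxylate
Product: 23 the 9-epimeric 4-nitrobenzoate of 22 (ester oxygen on the face turned to the C2=C3 bridge)
Conditions: PPh3, diisopropyl azodicarboxylate, 4-nitrobenzoic acid, toluene, 0 °C to rt
Reagents that add atoms: 4-nitrobenzoic acid, OC(=O)c1ccc(cc1)[N+](=O)[O-]
Why: Mitsunobu esterification proceeds by SN2 displacement of the oxyphosphonium group, the carboxylate entering from the unhindered face over the alkene bridge, which inverts the carbinol to the target configuration; the electron-poor alkene does not assist ionisation.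

Step 14
Reactants: 23 the 9-epimeric 4-nitrobenzoate of 22
Product: 24 9-hydroxy-3-pentanoyl-6-(pent-1-yn-1-yl)-1,4,4a,7,8,8a-hexahydro-1,4-ethanonaphthalene-2,5-dicarboxylic acid (target configuration at C9; in equilibrium with its cyclic lactol)
Conditions: LiOH, THF/MeOH/H2O, rt to 40 °C; then 1 M HCl to pH 3
Reagents that add atoms: lithium hydroxide, [Li+].[OH-]
Why: Hydroxide hydrolyses the two methyl esters and the nitrobenzoate in one operation; the cis 4-oxo-enoic acid that results sits in equilibrium with its cyclic lactol, the direct precursor of the second enol lactone.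

Step 15
Reactants: 24 9-hydroxy-3-pentanoyl-6-(pent-1-yn-1-yl)-1,4,4a,7,8,8a-hexahydro-1,4-ethanonaphthalene-2,5-dicarboxylic acid
Product: 26 target CNP0289078.1, via ring-A butylidene lactone acid 25 (not isolated)
Conditions: AgOTf (10 mol %), toluene, rt; then TsOH·H2O (20 mol %), 4 Å MS, 60 °C
Reagents that add atoms: none
Why: The silver salt activates the alkyne for 5-exo-dig anti-addition of the cis carboxylic acid, which gives the Z-butylidene lactone of ring A, and the sulfonic acid then dehydrates the lactol of the other unit through its acyloxycarbenium ion to the thermodynamically preferred Z-butylidene lactone; the secondary alcohol cannot eliminate toward the bridgehead and is too far from either carbonyl to lactonise.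

**Compound list**

1 | methyl acetoacetate | CC(=O)CC(=O)OC | starting material
2 | 2,2-dimethoxyacetaldehyde | COC(OC)C=O | starting material
3 | methyl (2Z)-2-acetyl-4,4-dimethoxybut-2-enoate | COC(=O)/C(=C\C(OC)OC)C(C)=O | intermediate
4 | methyl (2Z)-2-{1-[(tert-butyldimethylsilyl)oxy]ethenyl}-4,4-dimethoxybut-2-enoate | COC(=O)/C(=C\C(OC)OC)C(=C)O[Si](C)(C)C(C)(C)C | intermediate
5 | acrolein | C=CC=O | starting material
6 | methyl (5S,6S)-2-[(tert-butyldimethylsilyl)oxy]-6-(dimethoxymethyl)-5-formylcyclohex-1-ene-1-carboxylate | COC(=O)C1=C(O[Si](C)(C)C(C)(C)C)CC[C@H](C=O)[C@@H]1C(OC)OC | intermediate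
7 | triphenylphosphine hydrobromide | [Br-].[PH+](c1ccccc1)(c1ccccc1)c1ccccc1 | starting material
8 | ethyl vinyl ether | C=COCC | starting material
9 | (1-ethoxyethyl)triphenylphosphonium bromide | CCOC(C)[P+](c1ccccc1)(c1ccccc1)c1ccccc1.[Br-] | intermediate
10 | methyl 2-[(tert-butyldimethylsilyl)oxy]-6-(dimethoxymethyl)-5-(2-ethoxyprop-1-en-1-yl)cyclohex-1-ene-1-carboxylate (5,6-cis; enol ether E/Z mixture) | COC(=O)C1=C(O[Si](C)(C)C(C)(C)C)CC[C@H](C=C(C)OCC)[C@@H]1C(OC)OC | intermediate
11 | methyl 6-(dimethoxymethyl)-5-(2-ethoxyprop-1-en-1-yl)-2-{[(trifluoromethyl)sulfonyl]oxy}cyclohex-1-ene-1-carboxylate (5,6-cis) | COC(=O)C1=C(OS(=O)(=O)C(F)(F)F)CC[C@H](C=C(C)OCC)[C@@H]1C(OC)OC | intermediate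
12 | pent-1-yne | C#CCCC | starting material
13 | methyl 6-(dimethoxymethyl)-5-(2-ethoxyprop-1-en-1-yl)-2-(pent-1-yn-1-yl)cyclohex-1-ene-1-carboxylate (5,6-cis) | COC(=O)C1=C(C#CCCC)CC[C@H](C=C(C)OCC)[C@@H]1C(OC)OC | intermediate
14 | methyl 6-formyl-5-(2-oxopropyl)-2-(pent-1-yn-1-yl)cyclohex-1-ene-1-carboxylate (5,6-cis; keto aldehyde, not isolated) | COC(=O)C1=C(C#CCCC)CC[C@H](CC(C)=O)[C@@H]1C=O | intermediate
15 | methyl (4aR,8aR)-6-oxo-2-(pent-1-yn-1-yl)-3,4,4a,5,6,8a-hexahydronaphthalene-1-carboxylate | COC(=O)C1=C(C#CCCC)CC[C@@H]2CC(=O)C=C[C@H]12 | intermediate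
16 | methyl propiolate | C#CC(=O)OC | starting material
17 | pentanoic anhydride | CCCCC(=O)OC(=O)CCCC | starting material
18 | methyl 4-oxooct-2-ynoate | CCCCC(=O)C#CC(=O)OC | intermediate
19 | methyl 6-[(tert-butyldimethylsilyl)oxy]-2-(pent-1-yn-1-yl)-3,4,4a,8a-tetrahydronaphthalene-1-carboxylate (4a,8a-cis) | COC(=O)C1=C(C#CCCC)CC[C@@H]2C=C(O[Si](C)(C)C(C)(C)C)C=C[C@H]12 | intermediate
20 | dimethyl 9-[(tert-butyldimethylsilyl)oxy]-3-pentanoyl-6-(pent-1-yn-1-yl)-1,4,4a,7,8,8a-hexahydro-1,4-ethenonaphthalene-2,5-dicarboxylate (silyl enol ether cycloadduct, not isolated) | COC(=O)C2=C(C#CCCC)CC[C@@H]1[C@H]3C(C(=O)OC)=C(C(=O)CCCC)[C@H](C=C3O[Si](C)(C)C(C)(C)C)[C@H]21 | intermediate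
21 | dimethyl 9-oxo-3-pentanoyl-6-(pent-1-yn-1-yl)-1,4,4a,7,8,8a-hexahydro-1,4-ethanonaphthalene-2,5-dicarboxylate (ring A syn to the C9–C10 bridge) | COC(=O)C2=C(C#CCCC)CC[C@@H]1[C@H]3C(C(=O)OC)=C(C(=O)CCCC)[C@H](CC3=O)[C@H]21 | intermediate
22 | dimethyl 9-hydroxy-3-pentanoyl-6-(pent-1-yn-1-yl)-1,4,4a,7,8,8a-hexahydro-1,4-ethanonaphthalene-2,5-dicarboxylate (9-OH on the face turned to ring A) | COC(=O)C2=C(C#CCCC)CC[C@@H]1[C@H]3C(C(=O)OC)=C(C(=O)CCCC)[C@H](C[C@H]3O)[C@H]21 | intermediate
23 | 9-epimeric 4-nitrobenzoate of 22 (ester oxygen on the face turned to the C2=C3 bridge) | COC(=O)C2=C(C#CCCC)CC[C@@H]1[C@H]3C(C(=O)OC)=C(C(=O)CCCC)[C@H](C[C@@H]3OC(=O)c4ccc(cc4)[N+](=O)[O-])[C@H]21 | intermediate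
24 | 9-hydroxy-3-pentanoyl-6-(pent-1-yn-1-yl)-1,4,4a,7,8,8a-hexahydro-1,4-ethanonaphthalene-2,5-dicarboxylic acid (open form of the lactol; target configuration at C9) | OC(=O)C2=C(C#CCCC)CC[C@@H]1[C@H]3C(C(=O)O)=C(C(=O)CCCC)[C@H](C[C@@H]3O)[C@H]21 | intermediate
25 | ring-A (Z)-butylidene lactone of 24 carrying the remaining keto acid (not isolated) | CCC/C=C1\OC(=O)C2=C1CC[C@@H]1[C@H]3C(C(=O)O)=C(C(=O)CCCC)[C@H](C[C@@H]3O)[C@H]21 | intermediate
26 | CNP0289078.1, the hydroxylated bis-(Z)-butylidene bis-lactone | CCC/C=C1\OC(=O)C2=C1CC[C@@H]1[C@H]3C4=C(/C(=C/CCC)OC4=O)[C@H](C[C@@H]3O)[C@H]21 | target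

**Step count.** Total: 15 steps. Longest linear sequence: 13 steps (1, 2, 3, 5, 6, 7, 8, 10, 11, 12, 13, 14, 15).

**Steps most likely to fail, with fallbacks**

Step 8. The aldehyde freed from the acetal has an α-hydrogen that is also allylic, so enolisation can epimerise the ring-fusion carbon, or move the ring alkene into conjugation, before the aldol closure. The fallback never frees the aldehyde. It sets out from 13: buffered hydrolysis of the enol ether only (pyridinium tosylate, wet acetone) should give methyl ketone acetal F3. Kinetic enolisation at the methyl group (LiN(iPr)2, Me3SiCl, THF, −78 °C) gives terminal trimethylsilyl enol ether F4. A Mukaiyama aldol closure onto the acetal (Me3SiOTf, 10 mol %, CH2Cl2, −78 °C) gives β-methoxy ketone F5. Elimination of methanol with DBU then returns to the route at 15.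

Step 3. The cationic boron acid may ionise the allylic acetal or strip the silyl enol ether before cycloaddition, and facial discrimination on unsubstituted acrolein may be poor. The fallback sets out from 4 and changes both dienophile and activation: commercial 3-acryloyloxazolidin-2-one is bound in a two-point fashion by the much milder Cu(SbF6)2 complex of (S,S)-2,2′-(propane-2,2-diyl)bis(4-tert-butyl-4,5-dihydro-1,3-oxazole) (CH2Cl2, −40 °C) and should give N-acyl oxazolidinone adduct F1 with the same regio- and endo-selectivity. LiBH4 with MeOH in THF at 0 °C cleaves the imide to primary alcohol F2. Oxidation with 1,1,1-triacetoxy-1,1-dihydro-1,2-benziodoxol-3(1H)-one returns to the route at 6.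

Step 13. The hindered carbinol may resist activation, or the oxyphosphonium ion may collapse by elimination toward C10 instead of substitution. The fallback sets the carbinol under thermodynamic control. It sets out from 21: equilibrating Meerwein–Ponndorf–Verley reduction (Al(OiPr)3, propan-2-ol, a little acetone, toluene, 80 °C) should favour the less congested epimer with the hydroxyl turned toward the C2=C3 bridge, hydroxy diester F6. Saponification as in step 14 returns to the route at 24.

**Further compounds**

F1 | step 3 | methyl (5,6-cis)-2-[(tert-butyldimethylsilyl)oxy]-6-(dimethoxymethyl)-5-[(2-oxo-1,3-oxazolidin-3-yl)carbonyl]cyclohex-1-ene-1-carboxylate | COC(=O)C1=C(O[Si](C)(C)C(C)(C)C)CC[C@H](C(=O)N2CCOC2=O)[C@@H]1C(OC)OC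
F2 | step 3 | methyl (5,6-cis)-2-[(tert-butyldimethylsilyl)oxy]-6-(dimethoxymethyl)-5-(hydroxymethyl)cyclohex-1-ene-1-carboxylate | COC(=O)C1=C(O[Si](C)(C)C(C)(C)C)CC[C@H](CO)[C@@H]1C(OC)OC
F3 | step 8 | methyl (5,6-cis)-6-(dimethoxymethyl)-5-(2-oxopropyl)-2-(pent-1-yn-1-yl)cyclohex-1-ene-1-carboxylate | COC(=O)C1=C(C#CCCC)CC[C@H](CC(C)=O)[C@@H]1C(OC)OC
F4 | step 8 | methyl (5,6-cis)-6-(dimethoxymethyl)-2-(pent-1-yn-1-yl)-5-{2-[(trimethylsilyl)oxy]prop-2-en-1-yl}cyclohex-1-ene-1-carboxylate | COC(=O)C1=C(C#CCCC)CC[C@H](CC(=C)O[Si](C)(C)C)[C@@H]1C(OC)OC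
F5 | step 8 | methyl (4a,8a-cis)-8-methoxy-6-oxo-2-(pent-1-yn-1-yl)-3,4,4a,5,6,7,8,8a-octahydronaphthalene-1-carboxylate (C8 epimers) | COC(=O)C1=C(C#CCCC)CC[C@@H]2CC(=O)CC(OC)[C@H]12
F6 | step 13 | dimethyl 9-hydroxy-3-pentanoyl-6-(pent-1-yn-1-yl)-1,4,4a,7,8,8a-hexahydro-1,4-ethanonaphthalene-2,5-dicarboxylate (9-OH on the face turned to the C2=C3 bridge) | COC(=O)C2=C(C#CCCC)CC[C@@H]1[C@H]3C(C(=O)OC)=C(C(=O)CCCC)[C@H](C[C@@H]3O)[C@H]21
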